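| setting | Saturday's | Friday's | Monday's | flask |
|---|---|---|---|---|
| starting material | 0.15 M | 0.33 M | 0.22 M | 0.22 M |
| first nucleophile | 0.33 M | 0.33 M | 0.33 M | 0.330 M |
| second nucleophile | 0.132 M | 0.132 M | 0.26 M | 0.132 M |
| capture agent | 0.22 M | 0.22 M | 0.22 M | 0.220 M |
| remark | run made earlier | run made earlier | run made earlier |  |
| time |  |  |  | 40 min |

| run | time / min | target / % | starting material / % |
|---|---|---|---|
| Saturday's | 0.417 | 10 | 37 |
| Saturday's | 1.33 | 17 | 2 |
| Saturday's | 3.00 | 16 | 0 |
| Saturday's | 8.00 | 11 | 0 |
| Saturday's | 25.0 | 1 | 0 |
| Friday's | 0.417 | 20 | 38 |
| Friday's | 1.33 | 50 | 4 |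
| Friday's | 3.00 | 49 | 0 |
| Friday's | 8.00 | 27 | 0 |
| Friday's | 25.0 | 5 | 4 |
| Monday's | 0.417 | 4 | 34 |
| Monday's | 1.33 | 9 | 3 |
| Monday's | 3.00 | 8 | 1 |
| Monday's | 8.00 | 7 | 0 |
| Monday's | 25.0 | 1 | 0 |

(scatter of a reading: 1.5 percentage points)

- steps under discussion: second nucleophile + open intermediate -> other capture product; open intermediate -> side product; target -> over-reaction product; first nucleophile + open intermediate -> target; starting material -> open intermediate; open intermediate + capture agent -> trapped intermediate

- time up to 40 min at which target stands highest
- the amount of target, in percent of the starting material charged, at that time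

**Late times.** At 25.0 min target reads 1% in Saturday's run, 5% in Friday's and 1% in Monday's, and Friday's falls from 49% to 27% between 3.00 min and 8.00 min with starting material reading 0%, so the question lies early, in how much target forms at all.

**Excess share.** Peak readings of target go from 17% in Saturday's run to 50% in Friday's as [starting material] rises, and stand at 9% in Monday's, whose [starting material] lies between those two and whose [second nucleophile] is higher, which suggests that the second nucleophile takes the open intermediate first. The asked flask's 40.0% is its excess share: the part of the charged [starting material] that exceeds the charged [second nucleophile]. Saturday's run has 12.0%, Friday's 60.0%, Monday's −18.2%.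

**One number?** It is close but not enough: Saturday's peak reads above its share, Friday's below, and Monday's shows target despite a negative share, so the selectivity factor is finite and target also drains. The asked flask lies between Saturday's and Friday's, and a straight line through those peak readings gives 36.2%, at a time between 1.33 min and 3.00 min, where Friday's reads 50% and 49%.

The forecast puts the peak at 1.8 min, “since target forms late”, and its height at 32%, under the value reckoned here.

    second nucleophile + open intermediate → other capture product (k = 54.0 M⁻¹ s⁻¹)
    open intermediate → side product (k = 0.00230 s⁻¹)
    target → over-reaction product (k = 0.00170 s⁻¹)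
    first nucleophile + open intermediate → target (k = 2.40 M⁻¹ s⁻¹)
    starting material → open intermediate (k = 0.0410 s⁻¹)
    open intermediate + capture agent → trapped intermediate (k = 0.0230 M⁻¹ s⁻¹)

**Result, neighbour.** The flask peaks at 34.2% at 1.75 min, 5.8 percentage points under its excess share, with other capture product at 59.9% against a complement of 60.0%. With [second nucleophile] cut to 0.079 M, the neighbour flask has an excess share of 64.1%, and the same line, run a little past Friday's, gives 52.8%; that flask peaks at 55.0%. Its other capture product ends at 35.9% against a complement of 35.9%, and over-reaction product holds the most of the neighbour flask's starting material at 40.0 min, with 62.2%.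

The earlier runs and the new flask were generated by integration with made-up constants, noise included.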